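## Retrosynthetic overview

1. Labels used below: ring C1 (quaternary) – C2=C3 – C4 (ester O) – C5 (CH3, OH) – C6=C7 – C8 (C=O) – C9 (CH2OH)=C10 – C11H2; the target is 1S,4R,5R with three cis ring alkenes.
2. Target ⇒ late C4 acylation and deprotection ⇒ 11-membered dienone ⇒ Nozaki–Hiyama–Kishi closure of C8–C9 from a (Z)-enal/(Z)-vinyl iodide seco compound.
3. Seco compound ⇒ C1–C6 core: C7–C8 by Still–Gennari olefination, C9–C10 by Wittig homologation and enal α-iodination.
4. Core ⇒ C4–C5 aldol between a C1–C4 ynal and the lithium enolate of the (R)-lactic acid/pivalaldehyde dioxolanone (C5, C6, 5-CH3). C4 is then fixed by oxidation and asymmetric transfer hydrogenation, and the alkyne is reduced to the cis alkene. Ynal ⇒ geraniol by Sharpless epoxidation and epoxy silyl ether rearrangement (sets C1).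
5. Ring order: dioxolanone auxiliary ring (step 6), acetonide protecting ring (step 12), then the only ring of the target, the 11-membered carbocycle (step 26).

## Route

Step 1
Reactants: 1 geraniol
Product: 2 (2S,3S)-2,3-epoxygeraniol
Conditions: Ti(OiPr)4 (5 mol%), L-(+)-diethyl tartrate (7 mol%), t-BuOOH, 4 Å MS, CH2Cl2, −20 °C
Reagents that add atoms: tert-butyl hydroperoxide, CC(C)(C)OO
Why: Sharpless asymmetric epoxidation; the L-(+)-tartrate catalyst delivers oxygen to one face of the allylic alcohol to give the 2S,3S epoxide, and the remote trisubstituted alkene has no directing hydroxyl and is untouched.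

Step 2
Reactants: 2 (2S,3S)-2,3-epoxygeraniol
Product: 3 tert-butyldimethylsilyl ether of 2
Conditions: TBSCl, imidazole, DMF, 0 °C → rt
Reagents that add atoms: tert-butyldimethylsilyl chloride, CC(C)(C)[Si](C)(C)Cl
Why: Standard silylation of the primary alcohol, which supplies the siloxymethyl group that migrates in step 3.

Step 3
Reactants: 3 epoxy silyl ether
Product: 4 (S)-2-[(tert-butyldimethylsilyloxy)methyl]-2,6-dimethylhept-5-enal
Conditions: MeAl(OAr)2 (Ar = 4-bromo-2,6-di-tert-butylphenyl, 20 mol%), CH2Cl2, −78 → −20 °C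
Reagents that add atoms: none
Why: Yamamoto epoxy silyl ether rearrangement (semipinacol type); the bulky aluminium Lewis acid opens the epoxide at the tertiary carbon and the siloxymethyl group shifts anti to the leaving C–O bond, so the epoxide chirality is transferred with inversion into the quaternary centre (future C1).

Step 4
Reactants: 4 (S)-aldehyde
Product: 5 (R)-tert-butyl[(2-ethynyl-2,6-dimethylhept-5-en-1-yl)oxy]dimethylsilane
Conditions: dimethyl (1-diazo-2-oxopropyl)phosphonate, K2CO3, MeOH, 0 °C → rt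
Reagents that add atoms: dimethyl (1-diazo-2-oxopropyl)phosphonate, CC(=O)C(=[N+]=[N-])P(=O)(OC)OC
Why: Seyferth–Gilbert homologation in the Ohira–Bestmann form turns the aldehyde (future C2) into the terminal alkyne C2≡C3; the aldehyde has no α-hydrogen, so C1 cannot epimerise.

Step 5
Reactants: 5 (R)-alkyne
Product: 7 (R)-4-[(tert-butyldimethylsilyloxy)methyl]-4,8-dimethylnon-7-en-2-ynal, via lithium acetylide 6 (not isolated)
Conditions: n-BuLi, THF, −78 °C; DMF, −78 → 0 °C; poured into cold aq. KH2PO4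
Reagents that add atoms: N,N-dimethylformamide, CN(C)C=O
Why: Acetylide formylation with DMF gives the ynal (C4 aldehyde); the buffered reverse quench avoids amine addition to the ynal.

Step 6
Reactants: 8 (R)-lactic acid; 9 pivalaldehyde
Product: 10 (2R,5R)-2-tert-butyl-5-methyl-1,3-dioxolan-4-one
Conditions: TsOH (cat.), pentane, reflux with water separator; cis isomer crystallised from pentane at −78 °C
Reagents that add atoms: none
Why: Seebach acetalisation; the cis acetal crystallises and its acetal carbon stores the lactate chirality for the enolate step.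

Step 7
Reactants: 10 (2R,5R)-dioxolanone; 7 (R)-ynal
Product: 12 aldol adduct (2R,5S)-2-tert-butyl-5-[(4R)-4-[(tert-butyldimethylsilyloxy)methyl]-1-hydroxy-4,8-dimethylnon-7-en-2-yn-1-yl]-5-methyl-1,3-dioxolan-4-one as both carbinol epimers, via lithium enolate 11 (not isolated)
Conditions: LiN(iPr)2, THF, −78 °C; then 7, −78 °C; AcOH/THF quench at −78 °C
Reagents that add atoms: none
Why: Intermolecular aldol addition of Seebach's self-regeneration-of-stereocentres enolate forms C4–C5; the ynal attacks the enolate face opposite the tert-butyl group, which sets C5 (the new bond takes the place of the lactate hydrogen). The C4 carbinol forms as a mixture that is corrected in steps 8 and 9.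

Step 8
Reactants: 12 aldol adduct (epimer mixture)
Product: 13 ynone (2R,5S)-2-tert-butyl-5-[(4R)-4-[(tert-butyldimethylsilyloxy)methyl]-4,8-dimethylnon-7-en-2-ynoyl]-5-methyl-1,3-dioxolan-4-one
Conditions: Dess–Martin periodinane, NaHCO3, CH2Cl2, 0 °C → rt
Reagents that add atoms: none
Why: Dess–Martin oxidation converges both C4 epimers to one ynone; C5 is quaternary and cannot enolise.

Step 9
Reactants: 13 ynone
Product: 14 (1R)-propargylic alcohol (2R,5S)-2-tert-butyl-5-[(1R,4R)-4-[(tert-butyldimethylsilyloxy)methyl]-1-hydroxy-4,8-dimethylnon-7-en-2-yn-1-yl]-5-methyl-1,3-dioxolan-4-one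
Conditions: Ru[(S,S)-TsNCH(Ph)CH(Ph)NH](p-cymene) (5 mol%), iPrOH, 25 °C
Reagents that add atoms: none
Why: Noyori asymmetric transfer hydrogenation of an ynone; the alkyne is the directing π-substituent, and the S,S catalyst gives the same spatial arrangement as in (S)-alkynyl methyl carbinols, which here is the target C4 configuration (catalyst control).

Step 10
Reactants: 14 propargylic alcohol
Product: 15 (Z)-allylic alcohol (2R,5S)-2-tert-butyl-5-[(1R,2Z,4R)-4-[(tert-butyldimethylsilyloxy)methyl]-1-hydroxy-4,8-dimethylnona-2,7-dien-1-yl]-5-methyl-1,3-dioxolan-4-one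
Conditions: H2 (1 atm), Pd/CaCO3 poisoned with Pb(OAc)2, quinoline, EtOAc, rt
Reagents that add atoms: none
Why: Lindlar semi-hydrogenation adds hydrogen syn to give the cis C2=C3 alkene; the trisubstituted side-chain alkene is not reduced.

Step 11
Reactants: 15 (Z)-allylic alcohol
Product: 16 methyl (2S,3R,4Z,6R)-6-[(tert-butyldimethylsilyloxy)methyl]-2,3-dihydroxy-2,6,10-trimethylundeca-4,9-dienoate
Conditions: K2CO3 (0.3 equiv), MeOH, 0 °C
Reagents that add atoms: methanol, CO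
Why: Methanolysis of the acylal-type lactone releases pivalaldehyde and unmasks the C5 tertiary alcohol and the C6 methyl ester without touching the stereocentres.

Step 12
Reactants: 16 diol ester
Product: 17 methyl (4S,5R)-5-[(1Z,3R)-3-[(tert-butyldimethylsilyloxy)methyl]-3,7-dimethylocta-1,6-dien-1-yl]-2,2,4-trimethyl-1,3-dioxolane-4-carboxylate
Conditions: 2,2-dimethoxypropane, PPTS (10 mol%), CH2Cl2, rt
Reagents that add atoms: 2,2-dimethoxypropane, COC(C)(C)OC
Why: Acid-catalysed transacetalisation ties the C4/C5 diol into an acetonide, which protects both hydroxyls through the hydride, ylide and chromium steps.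

Step 13
Reactants: 17 acetonide silyl ether
Product: 18 primary alcohol methyl (4S,5R)-5-[(1Z,3R)-3-(hydroxymethyl)-3,7-dimethylocta-1,6-dien-1-yl]-2,2,4-trimethyl-1,3-dioxolane-4-carboxylate
Conditions: HF·pyridine, pyridine, THF, 0 °C → rt
Reagents that add atoms: none
Why: Fluoride cleavage of the primary silyl ether under buffered, non-basic conditions that leave the acetonide and ester intact.

Step 14
Reactants: 18 primary alcohol
Product: 19 aldehyde methyl (4S,5R)-5-[(1Z,3R)-3-formyl-3,7-dimethylocta-1,6-dien-1-yl]-2,2,4-trimethyl-1,3-dioxolane-4-carboxylate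
Conditions: Dess–Martin periodinane, NaHCO3, CH2Cl2, 0 °C → rt
Reagents that add atoms: none
Why: Dess–Martin oxidation; the aldehyde (future C11) sits on the quaternary C1 and has no α-hydrogen.

Step 15
Reactants: 19 aldehyde
Product: 20 vinyl compound methyl (4S,5R)-5-[(1Z,3S)-3-ethenyl-3,7-dimethylocta-1,6-dien-1-yl]-2,2,4-trimethyl-1,3-dioxolane-4-carboxylate
Conditions: Ph3PCH3Br, KOtBu, THF, 0 °C; then 19, 0 °C → rt
Reagents that add atoms: methyltriphenylphosphonium bromide, [Br-].C[P+](c1ccccc1)(c1ccccc1)c1ccccc1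
Why: Wittig methylenation adds the future C10 as a terminal alkene; the preformed ylide reacts with the aldehyde far faster than with the hindered ester.

Step 16
Reactants: 20 vinyl compound
Product: 22 primary alcohol methyl (4S,5R)-5-[(1Z,3S)-3-(2-hydroxyethyl)-3,7-dimethylocta-1,6-dien-1-yl]-2,2,4-trimethyl-1,3-dioxolane-4-carboxylate, via B-alkyl-9-borabicyclononane 21 (not isolated)
Conditions: 9-BBN (1.5 equiv), THF, 0 °C → rt; then 30% H2O2, pH 7 phosphate buffer, 0 °C → rt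
Reagents that add atoms: hydrogen peroxide, OO
Why: Hydroboration–oxidation; 9-BBN reacts only with the monosubstituted alkene, anti-Markovnikov, and leaves the hindered cis and trisubstituted alkenes alone.

Step 17
Reactants: 22 primary alcohol
Product: 23 aldehyde methyl (4S,5R)-5-[(1Z,3S)-3,7-dimethyl-3-(2-oxoethyl)octa-1,6-dien-1-yl]-2,2,4-trimethyl-1,3-dioxolane-4-carboxylate
Conditions: Dess–Martin periodinane, NaHCO3, CH2Cl2, 0 °C → rt
Reagents that add atoms: none
Why: Dess–Martin oxidation to the C10 aldehyde under neutral conditions.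

Step 18
Reactants: 23 aldehyde
Product: 24 (E)-enal methyl (4S,5R)-5-[(1Z,3S)-3,7-dimethyl-3-[(2E)-4-oxobut-2-en-1-yl]octa-1,6-dien-1-yl]-2,2,4-trimethyl-1,3-dioxolane-4-carboxylate
Conditions: Ph3P=CHCHO (1.3 equiv), toluene, 70 °C
Reagents that add atoms: (triphenylphosphoranylidene)acetaldehyde, O=CC=P(c1ccccc1)(c1ccccc1)c1ccccc1
Why: Wittig reaction with a stabilised ylide gives the E-enal and brings in C9 and the future CH2OH carbon.

Step 19
Reactants: 24 (E)-enal
Product: 25 (Z)-2-iodoenal methyl (4S,5R)-5-[(1Z,3S)-3-[(2Z)-3-iodo-4-oxobut-2-en-1-yl]-3,7-dimethylocta-1,6-dien-1-yl]-2,2,4-trimethyl-1,3-dioxolane-4-carboxylate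
Conditions: I2, pyridine, DMAP (0.2 equiv), CH2Cl2, 0 °C → rt, dark
Reagents that add atoms: iodine, II
Why: α-Iodination of the enal by a Baylis–Hillman-type amine addition, enolate iodination and elimination; it gives the (Z)-2-iodoenal with iodine cis to the C11 chain, the geometry needed for the ring alkene C9=C10.

Step 20
Reactants: 25 (Z)-2-iodoenal
Product: 26 (Z)-2-iodoallylic alcohol methyl (4S,5R)-5-[(1Z,3S)-3-[(2Z)-4-hydroxy-3-iodobut-2-en-1-yl]-3,7-dimethylocta-1,6-dien-1-yl]-2,2,4-trimethyl-1,3-dioxolane-4-carboxylate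
Conditions: NaBH4, CeCl3·7H2O, MeOH, −20 °C
Reagents that add atoms: none
Why: Luche 1,2-reduction of the enal; the hindered methyl ester and the vinyl iodide are not affected.

Step 21
Reactants: 26 iodoallylic alcohol
Product: 27 silyl ether methyl (4S,5R)-5-[(1Z,3S)-3-[(2Z)-4-(tert-butyldiphenylsilyloxy)-3-iodobut-2-en-1-yl]-3,7-dimethylocta-1,6-dien-1-yl]-2,2,4-trimethyl-1,3-dioxolane-4-carboxylate
Conditions: TBDPSCl, imidazole, CH2Cl2, rt
Reagents that add atoms: tert-butyl(chloro)diphenylsilane, CC(C)(C)[Si](Cl)(c1ccccc1)c1ccccc1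
Why: Silylation with an acid-stable group that survives the later acetonide hydrolysis and keeps the primary alcohol out of the final acylation.

Step 22
Reactants: 27 methyl ester
Product: 28 aldehyde (4S,5R)-5-[(1Z,3S)-3-[(2Z)-4-(tert-butyldiphenylsilyloxy)-3-iodobut-2-en-1-yl]-3,7-dimethylocta-1,6-dien-1-yl]-2,2,4-trimethyl-1,3-dioxolane-4-carbaldehyde
Conditions: iBu2AlH (1.2 equiv), CH2Cl2, −78 °C; MeOH, then aq. potassium sodium tartrate
Reagents that add atoms: none
Why: Partial DIBAL reduction; the α-alkoxy ester gives a chelated tetrahedral aluminate that is stable at −78 °C and releases the C6 aldehyde on work-up (no α-hydrogen, no epimerisation).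

Step 23
Reactants: 28 aldehyde
Product: 29 (Z)-enoate methyl (2Z)-3-[(4R,5R)-5-[(1Z,3S)-3-[(2Z)-4-(tert-butyldiphenylsilyloxy)-3-iodobut-2-en-1-yl]-3,7-dimethylocta-1,6-dien-1-yl]-2,2,4-trimethyl-1,3-dioxolan-4-yl]prop-2-enoate
Conditions: (CF3CH2O)2P(O)CH2CO2Me, KN(SiMe3)2, 18-crown-6, THF, −78 °C
Reagents that add atoms: methyl [bis(2,2,2-trifluoroethoxy)phosphoryl]acetate, COC(=O)CP(=O)(OCC(F)(F)F)OCC(F)(F)F
Why: Still–Gennari olefination; the electron-poor phosphonate eliminates under kinetic control to give the cis C6=C7 enoate.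

Step 24
Reactants: 29 (Z)-enoate
Product: 30 (Z)-allylic alcohol (2Z)-3-[(4R,5R)-5-[(1Z,3S)-3-[(2Z)-4-(tert-butyldiphenylsilyloxy)-3-iodobut-2-en-1-yl]-3,7-dimethylocta-1,6-dien-1-yl]-2,2,4-trimethyl-1,3-dioxolan-4-yl]prop-2-en-1-ol
Conditions: iBu2AlH (2.5 equiv), CH2Cl2, −78 °C; aq. potassium sodium tartrate
Reagents that add atoms: none
Why: DIBAL 1,2-reduction of the enoate to the allylic alcohol with retention of the cis geometry.

Step 25
Reactants: 30 (Z)-allylic alcohol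
Product: 31 seco (Z)-enal (2Z)-3-[(4R,5R)-5-[(1Z,3S)-3-[(2Z)-4-(tert-butyldiphenylsilyloxy)-3-iodobut-2-en-1-yl]-3,7-dimethylocta-1,6-dien-1-yl]-2,2,4-trimethyl-1,3-dioxolan-4-yl]prop-2-enal
Conditions: Dess–Martin periodinane, NaHCO3, CH2Cl2, 0 °C; used at once
Reagents that add atoms: none
Why: Buffered Dess–Martin oxidation gives the cis enal (C8) without isomerisation; the acetonide on the C5 oxygen prevents lactol formation.

Step 26
Reactants: 31 seco (Z)-enal
Product: 32 macrocyclic allylic alcohol (11-membered ring; C8–OH as both epimers; C4/C5 acetonide; C9–CH2OTBDPS; 1S,4R,5R; ring alkenes 2Z,6Z,9Z)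
Conditions: CrCl2 (10 equiv), NiCl2 (0.1 equiv), degassed DMSO/THF, 0.002 M, rt, slow addition
Reagents that add atoms: none
Why: Intramolecular Nozaki–Hiyama–Kishi reaction; nickel inserts into the C9–I bond with retention of geometry, the vinyl group passes to chromium and adds 1,2 to the aldehyde under high dilution to close the 11-membered ring. The new C8 centre is unselective and is removed in step 27.

Step 27
Reactants: 32 macrocyclic allylic alcohol
Product: 33 macrocyclic dienone (C8 ketone; C4/C5 acetonide; C9–CH2OTBDPS; 1S,4R,5R; 2Z,6Z,9Z)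
Conditions: Dess–Martin periodinane, NaHCO3, CH2Cl2, 0 °C → rt
Reagents that add atoms: none
Why: Dess–Martin oxidation of the doubly allylic alcohol gives the cross-conjugated dienone.

Step 28
Reactants: 33 macrocyclic dienone
Product: 34 dienone diol (free C4–OH and C5–OH; C9–CH2OTBDPS; 1S,4R,5R)
Conditions: AcOH/THF/H2O (3:1:1), 45 °C
Reagents that add atoms: none
Why: Acid hydrolysis of the acetonide; the silyl ether is stable to aqueous acetic acid, and the electron-poor enone disfavours ionisation at C5.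

Step 29
Reactants: 34 dienone diol; 35 3-methylbut-2-enoyl chloride
Product: 36 C4 3-methylbut-2-enoate of 34 (C5–OH free; C9–CH2OTBDPS)
Conditions: pyridine, DMAP (10 mol%), CH2Cl2, 0 °C
Reagents that add atoms: none
Why: DMAP-catalysed acylation; only the secondary allylic C4–OH reacts, since the tertiary C5–OH is too hindered and the primary alcohol is silylated. Pyridine as the only base limits ketene formation and deconjugation of the acyl group.

Step 30
Reactants: 36 silyl-protected ester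
Product: 37 target CNP0230506.6
Conditions: HF·pyridine, pyridine, THF, 0 °C → rt
Reagents that add atoms: none
Why: Buffered fluoride desilylation frees the primary allylic alcohol without touching the ester, the dienone or the tertiary alcohol.

## Compound list

1 | geraniol, (2E)-3,7-dimethylocta-2,6-dien-1-ol | CC(C)=CCC/C(C)=C/CO | starting material
2 | (2S,3S)-2,3-epoxygeraniol, [(2S,3S)-3-methyl-3-(4-methylpent-3-en-1-yl)oxiran-2-yl]methanol | CC(C)=CCC[C@]1(C)O[C@H]1CO | intermediate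
3 | tert-butyldimethyl{[(2S,3S)-3-methyl-3-(4-methylpent-3-en-1-yl)oxiran-2-yl]methoxy}silane | CC(C)=CCC[C@]1(C)O[C@H]1CO[Si](C)(C)C(C)(C)C | intermediate
4 | (S)-2-[(tert-butyldimethylsilyloxy)methyl]-2,6-dimethylhept-5-enal | CC(C)=CCC[C@@](C)(CO[Si](C)(C)C(C)(C)C)C=O | intermediate
5 | (R)-tert-butyl[(2-ethynyl-2,6-dimethylhept-5-en-1-yl)oxy]dimethylsilane | CC(C)=CCC[C@@](C)(CO[Si](C)(C)C(C)(C)C)C#C | intermediate
6 | lithium acetylide of 5 | CC(C)=CCC[C@@](C)(CO[Si](C)(C)C(C)(C)C)C#C[Li] | intermediate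
7 | (R)-4-[(tert-butyldimethylsilyloxy)methyl]-4,8-dimethylnon-7-en-2-ynal | CC(C)=CCC[C@@](C)(CO[Si](C)(C)C(C)(C)C)C#CC=O | intermediate
8 | (R)-lactic acid | C[C@@H](O)C(=O)O | starting material
9 | pivalaldehyde, 2,2-dimethylpropanal | CC(C)(C)C=O | starting material
10 | (2R,5R)-2-tert-butyl-5-methyl-1,3-dioxolan-4-one | C[C@H]1O[C@@H](C(C)(C)C)OC1=O | intermediate
11 | lithium (2R)-2-tert-butyl-5-methyl-1,3-dioxol-4-olate (enolate of 10) | CC1=C(O[Li])O[C@H](C(C)(C)C)O1 | intermediate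
12 | (2R,5S)-2-tert-butyl-5-[(4R)-4-[(tert-butyldimethylsilyloxy)methyl]-1-hydroxy-4,8-dimethylnon-7-en-2-yn-1-yl]-5-methyl-1,3-dioxolan-4-one, both carbinol epimers | CC(C)=CCC[C@@](C)(CO[Si](C)(C)C(C)(C)C)C#CC(O)[C@]1(C)O[C@@H](C(C)(C)C)OC1=O | intermediate
13 | (2R,5S)-2-tert-butyl-5-[(4R)-4-[(tert-butyldimethylsilyloxy)methyl]-4,8-dimethylnon-7-en-2-ynoyl]-5-methyl-1,3-dioxolan-4-one | CC(C)=CCC[C@@](C)(CO[Si](C)(C)C(C)(C)C)C#CC(=O)[C@]1(C)O[C@@H](C(C)(C)C)OC1=O | intermediate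
14 | (2R,5S)-2-tert-butyl-5-[(1R,4R)-4-[(tert-butyldimethylsilyloxy)methyl]-1-hydroxy-4,8-dimethylnon-7-en-2-yn-1-yl]-5-methyl-1,3-dioxolan-4-one | CC(C)=CCC[C@@](C)(CO[Si](C)(C)C(C)(C)C)C#C[C@@H](O)[C@]1(C)O[C@@H](C(C)(C)C)OC1=O | intermediate
15 | (2R,5S)-2-tert-butyl-5-[(1R,2Z,4R)-4-[(tert-butyldimethylsilyloxy)methyl]-1-hydroxy-4,8-dimethylnona-2,7-dien-1-yl]-5-methyl-1,3-dioxolan-4-one | CC(C)=CCC[C@@](C)(CO[Si](C)(C)C(C)(C)C)/C=C\[C@@H](O)[C@]1(C)O[C@@H](C(C)(C)C)OC1=O | intermediate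
16 | methyl (2S,3R,4Z,6R)-6-[(tert-butyldimethylsilyloxy)methyl]-2,3-dihydroxy-2,6,10-trimethylundeca-4,9-dienoate | CC(C)=CCC[C@@](C)(CO[Si](C)(C)C(C)(C)C)/C=C\[C@@H](O)[C@](C)(O)C(=O)OC | intermediate
17 | methyl (4S,5R)-5-[(1Z,3R)-3-[(tert-butyldimethylsilyloxy)methyl]-3,7-dimethylocta-1,6-dien-1-yl]-2,2,4-trimethyl-1,3-dioxolane-4-carboxylate | CC(C)=CCC[C@@](C)(CO[Si](C)(C)C(C)(C)C)/C=C\[C@H]1OC(C)(C)O[C@]1(C)C(=O)OC | intermediate
18 | methyl (4S,5R)-5-[(1Z,3R)-3-(hydroxymethyl)-3,7-dimethylocta-1,6-dien-1-yl]-2,2,4-trimethyl-1,3-dioxolane-4-carboxylate | CC(C)=CCC[C@@](C)(CO)/C=C\[C@H]1OC(C)(C)O[C@]1(C)C(=O)OC | intermediate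
19 | methyl (4S,5R)-5-[(1Z,3R)-3-formyl-3,7-dimethylocta-1,6-dien-1-yl]-2,2,4-trimethyl-1,3-dioxolane-4-carboxylate | CC(C)=CCC[C@@](C)(C=O)/C=C\[C@H]1OC(C)(C)O[C@]1(C)C(=O)OC | intermediate
20 | methyl (4S,5R)-5-[(1Z,3S)-3-ethenyl-3,7-dimethylocta-1,6-dien-1-yl]-2,2,4-trimethyl-1,3-dioxolane-4-carboxylate | CC(C)=CCC[C@@](C)(C=C)/C=C\[C@H]1OC(C)(C)O[C@]1(C)C(=O)OC | intermediate
21 | B-alkyl-9-borabicyclo[3.3.1]nonane adduct of 20 (boron on the terminal carbon of the former vinyl group) | CC(C)=CCC[C@@](C)(CCB1C2CCCC1CCC2)/C=C\[C@H]1OC(C)(C)O[C@]1(C)C(=O)OC | intermediate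
22 | methyl (4S,5R)-5-[(1Z,3S)-3-(2-hydroxyethyl)-3,7-dimethylocta-1,6-dien-1-yl]-2,2,4-trimethyl-1,3-dioxolane-4-carboxylate | CC(C)=CCC[C@@](C)(CCO)/C=C\[C@H]1OC(C)(C)O[C@]1(C)C(=O)OC | intermediate
23 | methyl (4S,5R)-5-[(1Z,3S)-3,7-dimethyl-3-(2-oxoethyl)octa-1,6-dien-1-yl]-2,2,4-trimethyl-1,3-dioxolane-4-carboxylate | CC(C)=CCC[C@@](C)(CC=O)/C=C\[C@H]1OC(C)(C)O[C@]1(C)C(=O)OC | intermediate
24 | methyl (4S,5R)-5-[(1Z,3S)-3,7-dimethyl-3-[(2E)-4-oxobut-2-en-1-yl]octa-1,6-dien-1-yl]-2,2,4-trimethyl-1,3-dioxolane-4-carboxylate | CC(C)=CCC[C@@](C)(C/C=C/C=O)/C=C\[C@H]1OC(C)(C)O[C@]1(C)C(=O)OC | intermediate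
25 | methyl (4S,5R)-5-[(1Z,3S)-3-[(2Z)-3-iodo-4-oxobut-2-en-1-yl]-3,7-dimethylocta-1,6-dien-1-yl]-2,2,4-trimethyl-1,3-dioxolane-4-carboxylate | CC(C)=CCC[C@@](C)(C/C=C(\I)C=O)/C=C\[C@H]1OC(C)(C)O[C@]1(C)C(=O)OC | intermediate
26 | methyl (4S,5R)-5-[(1Z,3S)-3-[(2Z)-4-hydroxy-3-iodobut-2-en-1-yl]-3,7-dimethylocta-1,6-dien-1-yl]-2,2,4-trimethyl-1,3-dioxolane-4-carboxylate | CC(C)=CCC[C@@](C)(C/C=C(\I)CO)/C=C\[C@H]1OC(C)(C)O[C@]1(C)C(=O)OC | intermediate
27 | methyl (4S,5R)-5-[(1Z,3S)-3-[(2Z)-4-(tert-butyldiphenylsilyloxy)-3-iodobut-2-en-1-yl]-3,7-dimethylocta-1,6-dien-1-yl]-2,2,4-trimethyl-1,3-dioxolane-4-carboxylate | CC(C)=CCC[C@@](C)(C/C=C(\I)CO[Si](c1ccccc1)(c1ccccc1)C(C)(C)C)/C=C\[C@H]1OC(C)(C)O[C@]1(C)C(=O)OC | intermediate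
28 | (4S,5R)-5-[(1Z,3S)-3-[(2Z)-4-(tert-butyldiphenylsilyloxy)-3-iodobut-2-en-1-yl]-3,7-dimethylocta-1,6-dien-1-yl]-2,2,4-trimethyl-1,3-dioxolane-4-carbaldehyde | CC(C)=CCC[C@@](C)(C/C=C(\I)CO[Si](c1ccccc1)(c1ccccc1)C(C)(C)C)/C=C\[C@H]1OC(C)(C)O[C@]1(C)C=O | intermediate
29 | methyl (2Z)-3-[(4R,5R)-5-[(1Z,3S)-3-[(2Z)-4-(tert-butyldiphenylsilyloxy)-3-iodobut-2-en-1-yl]-3,7-dimethylocta-1,6-dien-1-yl]-2,2,4-trimethyl-1,3-dioxolan-4-yl]prop-2-enoate | CC(C)=CCC[C@@](C)(C/C=C(\I)CO[Si](c1ccccc1)(c1ccccc1)C(C)(C)C)/C=C\[C@H]1OC(C)(C)O[C@]1(C)/C=C\C(=O)OC | intermediate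
30 | (2Z)-3-[(4R,5R)-5-[(1Z,3S)-3-[(2Z)-4-(tert-butyldiphenylsilyloxy)-3-iodobut-2-en-1-yl]-3,7-dimethylocta-1,6-dien-1-yl]-2,2,4-trimethyl-1,3-dioxolan-4-yl]prop-2-en-1-ol | CC(C)=CCC[C@@](C)(C/C=C(\I)CO[Si](c1ccccc1)(c1ccccc1)C(C)(C)C)/C=C\[C@H]1OC(C)(C)O[C@]1(C)/C=C\CO | intermediate
31 | (2Z)-3-[(4R,5R)-5-[(1Z,3S)-3-[(2Z)-4-(tert-butyldiphenylsilyloxy)-3-iodobut-2-en-1-yl]-3,7-dimethylocta-1,6-dien-1-yl]-2,2,4-trimethyl-1,3-dioxolan-4-yl]prop-2-enal | CC(C)=CCC[C@@](C)(C/C=C(\I)CO[Si](c1ccccc1)(c1ccccc1)C(C)(C)C)/C=C\[C@H]1OC(C)(C)O[C@]1(C)/C=C\C=O | intermediate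
32 | macrocyclic allylic alcohol: 11-membered ring, C8–OH (both epimers), C4/C5 acetonide, C9–CH2OTBDPS, 1S,4R,5R, ring alkenes 2Z,6Z,9Z | CC(C)=CCC[C@]1(C)/C=C\[C@H]2OC(C)(C)O[C@]2(C)/C=C\C(O)/C(CO[Si](c3ccccc3)(c3ccccc3)C(C)(C)C)=C\C1 | intermediate
33 | macrocyclic dienone: C8 ketone, C4/C5 acetonide, C9–CH2OTBDPS, 1S,4R,5R, 2Z,6Z,9Z | CC(C)=CCC[C@]1(C)/C=C\[C@H]2OC(C)(C)O[C@]2(C)/C=C\C(=O)/C(CO[Si](c3ccccc3)(c3ccccc3)C(C)(C)C)=C\C1 | intermediate
34 | dienone diol: C4–OH and C5–OH free, C9–CH2OTBDPS, 1S,4R,5R, 2Z,6Z,9Z | CC(C)=CCC[C@]1(C)/C=C\[C@@H](O)[C@](C)(O)/C=C\C(=O)/C(CO[Si](c2ccccc2)(c2ccccc2)C(C)(C)C)=C\C1 | intermediate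
35 | 3-methylbut-2-enoyl chloride (senecioyl chloride) | CC(C)=CC(=O)Cl | starting material
36 | C4 3-methylbut-2-enoate of 34 (C5–OH free, C9–CH2OTBDPS) | CC(C)=CCC[C@]1(C)/C=C\[C@@H](OC(=O)C=C(C)C)[C@](C)(O)/C=C\C(=O)/C(CO[Si](c2ccccc2)(c2ccccc2)C(C)(C)C)=C\C1 | intermediate
37 | CNP0230506.6: (1S,4R,5R; 2Z,6Z,9Z) 11-membered trienone with C4 3-methylbut-2-enoate, C5–OH and C9–CH2OH | CC(C)=CCC[C@]1(C)/C=C\[C@@H](OC(=O)C=C(C)C)[C@](C)(O)/C=C\C(=O)/C(CO)=C\C1 | target

## Step count and risks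

Total steps: 30. Longest linear sequence: 29 (geraniol to target, steps 1–5 and 7–30); step 6 is a one-step side branch.

**Step 3 (epoxy silyl ether rearrangement).** The tertiary cation can be diverted to a hydride shift or to cyclisation onto the side-chain alkene. The fallback sets out from 1 and comes back at 5, and forms the quaternary centre by C–C bond formation instead of a 1,2-shift. Geraniol is epoxidised with D-(−)-diethyl tartrate to (2R,3R)-2,3-epoxygeraniol F1. The alane Me2AlC≡CSiMe3 opens the epoxide at the tertiary carbon with inversion to give the alkynyl diol (2S,3R)-3-methyl-3-(4-methylpent-3-en-1-yl)-5-(trimethylsilyl)pent-4-yne-1,2-diol F2. NaIO4 cleaves this to the aldehyde (R)-2,6-dimethyl-2-[(trimethylsilyl)ethynyl]hept-5-enal F3, NaBH4 gives the neopentyl alcohol F4, and TBSCl/imidazole gives the silyl ether F5. K2CO3 in MeOH then removes the alkynyl silyl group to give 5. The enantiomeric epoxide is needed because here the incoming carbon becomes the alkyne and the old epoxide carbon becomes the CH2O arm.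

**Step 9 (transfer hydrogenation).** The ketone sits next to a fully substituted carbon and may reduce slowly. The fallback sets out from 12 and comes back at 14 with no new compound. The two carbinol epimers of 12 are separated by chromatography, and the 1R epimer is 14. The unwanted epimer is recycled by the oxidation of step 8 and a non-selective NaBH4/CeCl3 reduction back to 12, so C4 is set by resolution and recycling instead of catalyst control.

**Step 26 (Nozaki–Hiyama–Kishi ring closure).** Closure of a strained 11-membered ring competes with dimerisation and reduction of the vinyl iodide. The fallback sets out from 27 and comes back at 33, and forms the dienone carbonyl during a carbonylative ring closure. Me3SnSnMe3 and Pd(PPh3)4 convert the vinyl iodide to the vinylstannane ester F6. iBu2AlH at −78 °C gives the aldehyde F7, and the Stork–Zhao reagent (Ph3PCH2I iodide, NaN(SiMe3)2) gives the cis vinyl iodide F8. Intramolecular carbonylative Stille coupling (PdCl2(MeCN)2, CO 3 atm, DMF, high dilution) inserts CO between C7 and C9 and gives 33 directly.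

Further compounds
F1 | step 3 | (2R,3R)-2,3-epoxygeraniol | CC(C)=CCC[C@@]1(C)O[C@@H]1CO
F2 | step 3 | (2S,3R)-3-methyl-3-(4-methylpent-3-en-1-yl)-5-(trimethylsilyl)pent-4-yne-1,2-diol | CC(C)=CCC[C@@](C)([C@H](O)CO)C#C[Si](C)(C)C
F3 | step 3 | (R)-2,6-dimethyl-2-[(trimethylsilyl)ethynyl]hept-5-enal | CC(C)=CCC[C@@](C)(C=O)C#C[Si](C)(C)C
F4 | step 3 | (R)-2,6-dimethyl-2-[(trimethylsilyl)ethynyl]hept-5-en-1-ol | CC(C)=CCC[C@@](C)(CO)C#C[Si](C)(C)C
F5 | step 3 | (R)-tert-butyl({2,6-dimethyl-2-[(trimethylsilyl)ethynyl]hept-5-en-1-yl}oxy)dimethylsilane | CC(C)=CCC[C@@](C)(CO[Si](C)(C)C(C)(C)C)C#C[Si](C)(C)C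
F0 | step 9 | none | none
F6 | step 26 | vinylstannane ester: 27 with iodine replaced by trimethylstannyl | CC(C)=CCC[C@@](C)(C/C=C(\[Sn](C)(C)C)CO[Si](c1ccccc1)(c1ccccc1)C(C)(C)C)/C=C\[C@H]1OC(C)(C)O[C@]1(C)C(=O)OC
F7 | step 26 | vinylstannane aldehyde: F6 with the methyl ester reduced to the aldehyde | CC(C)=CCC[C@@](C)(C/C=C(\[Sn](C)(C)C)CO[Si](c1ccccc1)(c1ccccc1)C(C)(C)C)/C=C\[C@H]1OC(C)(C)O[C@]1(C)C=O
F8 | step 26 | cis vinyl iodide vinylstannane: F7 with the aldehyde converted to (Z)-CH=CHI | CC(C)=CCC[C@@](C)(C/C=C(\[Sn](C)(C)C)CO[Si](c1ccccc1)(c1ccccc1)C(C)(C)C)/C=C\[C@H]1OC(C)(C)O[C@]1(C)/C=C\I
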